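Two questions, and one quantity answers both.

| flask | free monomer | transfer agent | initiator | impurity | remark | time |
|---|---|---|---|---|---|---|
| dawn | 0.25 M | 0.15 M | 12 mM | 2.7 mM | run made earlier |  |
| autumn | 1 M | 0.15 M | 12 mM | 2.7 mM | run made earlier |  |
| noon | 0.50 M | 0.15 M | 6 mM | 2.7 mM | run made earlier |  |
| flask | 0.50 M | 0.150 M | 12 mM | 2.7 mM |  | 4.0 h |

| run | time / h | monomer in chains / % | free monomer / % |
|---|---|---|---|
| dawn | 0.250 | 0.6 | 98.8 |
| dawn | 0.833 | 3.6 | 96.6 |
| dawn | 1.33 | 3.6 | 95.6 |
| dawn | 2.00 | 7.0 | 93.6 |
| dawn | 3.00 | 9.2 | 90.7 |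
| dawn | 4.00 | 9.5 | 90.3 |
| autumn | 0.333 | 1.2 | 99.4 |
| autumn | 0.500 | 4.1 | 96.8 |
| autumn | 0.833 | 5.1 | 96.2 |
| autumn | 1.33 | 6.9 | 93.4 |
| autumn | 2.50 | 6.5 | 92.4 |
| autumn | 4.00 | 7.8 | 91.3 |
| noon | 0.333 | 0.8 | 100.3 |
| noon | 1.00 | 1.5 | 99.2 |
| noon | 2.00 | 3.7 | 97.1 |
| noon | 3.00 | 2.1 | 96.8 |
| noon | 4.00 | 3.2 | 96.8 |

(readings scatter by 0.5 percentage points)

- the average divides the monomer in chains by the number of chains begun, living and dead together
- steps thought possible: free monomer + initiator -> living end + monomer in chains; free monomer + living end -> monomer in chains + living end; living end + transfer agent -> dead chain; living end -> dead end A; initiator + impurity -> spent initiator B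
- the earlier runs do not show the number of chains; that part of a forecast is a guess

- average number of monomer units in a chain (chains begun, living or dead) at 4.0 h
- part of the free monomer that has reacted at 4.0 h

In the noon run, free monomer stops falling: it reads 96.8 % at 3.00 h and 96.8 % at 4.00 h. Assume each impurity destroys one initiator and each remaining initiator starts one chain, and call u = c(initiator) − c(impurity) the useful initiator. Now turn the question round: on that assumption, no reaction asks for u at zero, yet this flask has more initiator than impurity, c(initiator) of 12 mM against c(impurity) of 2.7 mM, so it stands at u = 9.30 mM.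

The dawn and autumn runs share that u. Their c(free monomer) differs by a factor of 4.00, and still their last readings of monomer in chains are 9.5 % and 7.8 %. Their mean divided by u gives g, the fraction of free monomer reacted at the plateau per molar of useful initiator: g = 9.30 M⁻¹. The noon run is a separate check: with u = 3.30 mM, g predicts 3.07 %, and it reads 3.2 %.

For this flask I reckon c = g·u = 8.65 %. Units per chain are then g·c(free monomer) = 4.65, a guess, since no run shows the chains.

The forecast gave 9 % and 5 units, somewhat above my figures, holding that “the number of chains is fixed by the initiator”.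

The flask gives 8.37 % and 4.53 units per chain.

    free monomer + initiator → living end + monomer in chains (k = 2.71 M⁻¹ h⁻¹)
    free monomer + living end → monomer in chains + living end, rate k2*[living end]*[free monomer] (k = 16.8 M⁻¹ h⁻¹)
    living end + transfer agent → dead chain (kL = 0.167 M⁻¹ h⁻¹)
    living end → dead end A (k = 2.23 h⁻¹)
    initiator + impurity → spent initiator B (k = 8070 M⁻¹ h⁻¹)

At the end this flask keeps less of its initiator than of its free monomer: 0.48 % of the charge against 92 %. This flask's own conversion over u comes to 9.00 M⁻¹, beside g of 9.30 M⁻¹. A neighbour flask charged with 4.80 mM of initiator has u = 2.10 mM, so g predicts 1.95 % and 4.65 units, and that neighbour stands at 1.95 % with 4.66 units per chain.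

All runs were generated by integration for substances that don't exist; scatter was added.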